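Ring A of juglanin A carries OMe, the diaryl ether oxygen on the adjacent carbon and the chain end C7 para to OMe. This pattern is what forms when an aryl ethynyl ether adds across C3 and C6 of a 3-methoxy-6-alkyl-2-pyrone and CO2 is lost, so the diaryl ether C–O bond is never made by coupling: the oxygen arrives as an alkynyl ether of the ring B phenol. One thermal intramolecular Diels–Alder/decarboxylation builds ring A and the 15-membered ring together. The precursor is a 3-methoxy-2-pyrone joined at C6 through the C7–C1 ketone chain to ring B, which bears MOM-protected OH, OMe and the terminal ethynyl ether.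

Key step: step 14

Remark: the C5 ketone is created after the last organolithium step and is therefore carried unprotected; the target has no stereocentre; but-3-enylzinc bromide and tert-butyl methoxyacetate are taken as purchasable.

Step 1
Reactants: 1 2-methoxyresorcinol
Product: 2 2-methoxy-3-[(triisopropylsilyl)oxy]phenol
Conditions: NaH (1.0 equiv), THF, 0 °C; TIPSCl (1.0 equiv), 0 → 25 °C
Reagents that add atoms: chlorotriisopropylsilane (TIPSCl), CC(C)[Si](Cl)(C(C)C)C(C)C
Why: O-silylation of the mono-phenoxide of the symmetric diol should stop largely at the mono-ether, because the first bulky TIPS group crowds the central methoxy and the second hydroxyl, and recovered diol and bis-ether can be recycled.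

Step 2
Reactants: 2 2-methoxy-3-[(triisopropylsilyl)oxy]phenol
Product: 3 [2-methoxy-3-(methoxymethoxy)phenoxy]triisopropylsilane
Conditions: MOMCl, i-Pr2NEt, CH2Cl2, 0 → 25 °C
Reagents that add atoms: chloromethyl methyl ether (MOMCl), COCCl
Why: Routine O-alkylation of the remaining phenol installs the MOM acetal, which later directs metalation and masks the ring B phenol to the end.

Step 3
Reactants: 3 [2-methoxy-3-(methoxymethoxy)phenoxy]triisopropylsilane
Product: 5 [4-iodo-2-methoxy-3-(methoxymethoxy)phenoxy]triisopropylsilane, via aryllithium 4 (not isolated)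
Conditions: n-BuLi, TMEDA, Et2O, 0 °C; I2, THF, −78 → 25 °C
Reagents that add atoms: iodine, II
Why: Directed ortho-metalation should give one regioisomer, since the MOM ether is the strongest director, its only free ortho position is C4, and the bulky silyl ether does not direct.

Step 4
Reactants: 5 [4-iodo-2-methoxy-3-(methoxymethoxy)phenoxy]triisopropylsilane; 6 but-3-en-1-ylzinc bromide
Product: 7 [4-(but-3-en-1-yl)-2-methoxy-3-(methoxymethoxy)phenoxy]triisopropylsilane
Conditions: PdCl2(dppf) (3 mol%), THF, 50 °C
Reagents that add atoms: none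
Why: Negishi coupling of a primary alkylzinc halide with an aryl iodide is reliable (the bidentate phosphine suppresses beta-hydride elimination) and attaches C1–C4 as a terminal alkene that is inert to the organolithium step.

Step 5
Reactants: 7 [4-(but-3-en-1-yl)-2-methoxy-3-(methoxymethoxy)phenoxy]triisopropylsilane; 8 trichloroethylene
Product: 10 1-(but-3-en-1-yl)-4-{[(E)-1,2-dichloroethenyl]oxy}-3-methoxy-2-(methoxymethoxy)benzene, via cesium phenolate 9 (not isolated)
Conditions: CsF, DMF, 25 °C; then K2CO3, Cl2C=CHCl, 70 °C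
Reagents that add atoms: none
Why: Fluoride cleaves the aryl silyl ether and the phenoxide adds anti to dichloroacetylene generated in the flask from trichloroethylene, the standard entry to E-dichlorovinyl ethers as ynol ether precursors.

Step 6
Reactants: 10 1-(but-3-en-1-yl)-4-{[(E)-1,2-dichloroethenyl]oxy}-3-methoxy-2-(methoxymethoxy)benzene
Product: 13 1-(but-3-en-1-yl)-3-methoxy-2-(methoxymethoxy)-4-{[(triisopropylsilyl)ethynyl]oxy}benzene, via chloroethynyl ether 11 (not isolated), via lithium acetylide 12 (not isolated)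
Conditions: n-BuLi (2.2 equiv), THF, −78 → −40 °C; TIPSOTf, −78 → 0 °C
Reagents that add atoms: triisopropylsilyl triflate (TIPSOTf), CC(C)[Si](OS(=O)(=O)C(F)(F)F)(C(C)C)C(C)C
Why: Dehydrochlorination followed by chlorine–lithium exchange gives the aryloxyacetylide, which is silylated on carbon; the MOM ether has no free ortho position, the alkene is inert at low temperature, and the TIPS cap stabilises the ynol ether for the next two steps.

Step 7
Reactants: 14 pent-4-ynoic acid
Product: 15 S-phenyl pent-4-ynethioate
Conditions: PhSH, DCC, DMAP (cat.), CH2Cl2, 0 → 25 °C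
Reagents that add atoms: thiophenol, Sc1ccccc1
Why: Steglich-type thioesterification turns the acid into the acyl donor needed for the later ketone synthesis without touching the terminal alkyne.

Step 8
Reactants: 16 tert-butyl 2-methoxyacetate; 17 ethyl formate
Product: 18 sodium (1E)-3-tert-butoxy-2-methoxy-3-oxoprop-1-en-1-olate
Conditions: NaH, Et2O/THF, 0 → 25 °C; salt collected by filtration
Reagents that add atoms: sodium hydride, [Na+].[H-]
Why: Crossed Claisen condensation of the alkoxyacetate enolate with a non-enolisable formate is driven by formation of the stabilised, chelated sodium enolate.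

Step 9
Reactants: 18 sodium (1E)-3-tert-butoxy-2-methoxy-3-oxoprop-1-en-1-olate
Product: 19 tert-butyl (2E)-2-methoxy-3-{[(trifluoromethyl)sulfonyl]oxy}prop-2-enoate
Conditions: Tf2O, CH2Cl2, −78 → 0 °C
Reagents that add atoms: triflic anhydride, O=S(=O)(OS(=O)(=O)C(F)(F)F)C(F)(F)F
Why: O-sulfonylation of the sodium chelate, in which the enolate oxygen and the ester carbonyl share the cation in a non-coordinating solvent, should place the triflate cis to the ester (E), the geometry needed for lactonisation.

Step 10
Reactants: 15 S-phenyl pent-4-ynethioate; 19 tert-butyl (2E)-2-methoxy-3-{[(trifluoromethyl)sulfonyl]oxy}prop-2-enoate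
Product: 20 tert-butyl (2E)-2-methoxy-8-oxo-8-(phenylsulfanyl)oct-2-en-4-ynoate
Conditions: PdCl2(PPh3)2 (3 mol%), CuI (6 mol%), i-Pr2NEt, THF, 25 °C
Reagents that add atoms: none
Why: Sonogashira coupling of an electron-poor enol triflate proceeds at room temperature with retention of alkene geometry, and the hindered tertiary amine avoids addition–elimination at the beta-carbon and aminolysis of the aryl thioester.

Step 11
Reactants: 20 tert-butyl (2E)-2-methoxy-8-oxo-8-(phenylsulfanyl)oct-2-en-4-ynoate
Product: 22 S-phenyl 3-(3-methoxy-2-oxo-2H-pyran-6-yl)propanethioate, via enynoic acid 21 (not isolated)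
Conditions: TFA, CH2Cl2, 0 → 25 °C; evaporate; ZnBr2 (20 mol%), THF, 25–40 °C
Reagents that add atoms: none
Why: Acidolysis frees the carboxylic acid, and ZnBr2-catalysed 6-endo-dig lactonisation of 2-en-4-ynoic acids whose alkyne is cis to the carboxyl is an established 2-pyrone synthesis to which the thioester is inert.

Step 12
Reactants: 13 1-(but-3-en-1-yl)-3-methoxy-2-(methoxymethoxy)-4-{[(triisopropylsilyl)ethynyl]oxy}benzene; 22 S-phenyl 3-(3-methoxy-2-oxo-2H-pyran-6-yl)propanethioate
Product: 24 3-methoxy-6-{7-[3-methoxy-2-(methoxymethoxy)-4-{[(triisopropylsilyl)ethynyl]oxy}phenyl]-3-oxoheptyl}-2H-pyran-2-one, via B-alkyl-9-BBN 23 (not isolated)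
Conditions: 13, 9-BBN, THF, 0 → 25 °C; then 22, Pd(PPh3)4 (5 mol%), Cu(O2CC4H3S) (CuTC), Cs2CO3, THF, 45 °C
Reagents that add atoms: none
Why: Anti-Markovnikov hydroboration by 9-BBN is selective for the monosubstituted alkene over the hindered silyl-capped alkyne, and the B-alkyl group is then transferred to the thioester in a Liebeskind–Srogl ketone synthesis, which forms the C4–C5 bond and the C5 ketone under conditions mild enough for the pyrone and the silyl ynol ether.

Step 13
Reactants: 24 3-methoxy-6-{7-[3-methoxy-2-(methoxymethoxy)-4-{[(triisopropylsilyl)ethynyl]oxy}phenyl]-3-oxoheptyl}-2H-pyran-2-one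
Product: 25 6-{7-[4-(ethynyloxy)-3-methoxy-2-(methoxymethoxy)phenyl]-3-oxoheptyl}-3-methoxy-2H-pyran-2-one
Conditions: TBAF, THF (1% H2O), −20 °C; used at once
Reagents that add atoms: none
Why: Fluoride cleaves the C(sp)–Si bond at low temperature with water as the proton source, and the terminal aryl ethynyl ether is carried on immediately because it is prone to hydration and oligomerisation.

Step 14
Reactants: 25 6-{7-[4-(ethynyloxy)-3-methoxy-2-(methoxymethoxy)phenyl]-3-oxoheptyl}-3-methoxy-2H-pyran-2-one
Product: 27 juglanin A methoxymethyl ether, via bridged lactone 26 (not isolated)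
Conditions: 1,2-dichlorobenzene (1 mM, degassed), BHT, 2,6-di-tert-butyl-4-methylpyridine, base-washed glassware, slow addition, 180 °C
Reagents that add atoms: none
Why: Proposed new method: the ynol ether adds across C3 and C6 of the pyrone in a [4+2] cycloaddition, its nucleophilic terminal carbon bonding to the electrophilic C6 and its oxygen-bearing carbon to C3, and the bridged lactone 26 then loses CO2 in an irreversible retro-[4+2] step that aromatises ring A. The closest known reactions are intramolecular 2-pyrone–alkyne Diels–Alder/decarboxylation cascades that close bent cyclophane arenes, and intermolecular pyrone cycloadditions with ynamines and alkynyl ethers; a 3-methoxypyrone, an aryl ynol ether and a ring of this size have not been combined. Ring A (six-membered) closes by the cycloaddition itself, which forms both new C–C bonds. The 15-membered ring closes in the same event as a macrocyclisation across the tether, because the chain links C6 to the ynol oxygen on the carbon that ends up meta to it; high dilution and slow addition hold back intermolecular ynol ether reactions. No stereocentre is formed. The step needs regioselectivity (terminal alkyne carbon to C6), which the matched polarity of the two partners secures; the 3-methoxy group weakens the pyrone as an acceptor, so a high temperature is expected, and the acid scavenger and radical inhibitor protect the ynol ether.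

Step 15
Reactants: 27 juglanin A methoxymethyl ether
Product: 28 juglanin A
Conditions: 2 M aq HCl, THF, 45 °C
Reagents that add atoms: none
Why: Aqueous acid hydrolyses the aryl MOM acetal while the ketone, both methyl ethers and the diaryl ether are stable, so the step should deliver the target directly.

Compound list
1 | 2-methoxybenzene-1,3-diol (2-methoxyresorcinol) | COc1c(O)cccc1O | starting material
2 | 2-methoxy-3-[(triisopropylsilyl)oxy]phenol | COc1c(O)cccc1O[Si](C(C)C)(C(C)C)C(C)C | intermediate
3 | [2-methoxy-3-(methoxymethoxy)phenoxy]triisopropylsilane | COCOc1cccc(O[Si](C(C)C)(C(C)C)C(C)C)c1OC | intermediate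
4 | {3-methoxy-2-(methoxymethoxy)-4-[(triisopropylsilyl)oxy]phenyl}lithium | [Li]c1ccc(O[Si](C(C)C)(C(C)C)C(C)C)c(OC)c1OCOC | intermediate
5 | [4-iodo-2-methoxy-3-(methoxymethoxy)phenoxy]triisopropylsilane | Ic1ccc(O[Si](C(C)C)(C(C)C)C(C)C)c(OC)c1OCOC | intermediate
6 | but-3-en-1-ylzinc bromide | C=CCC[Zn]Br | starting material
7 | [4-(but-3-en-1-yl)-2-methoxy-3-(methoxymethoxy)phenoxy]triisopropylsilane | C=CCCc1ccc(O[Si](C(C)C)(C(C)C)C(C)C)c(OC)c1OCOC | intermediate
8 | trichloroethylene | ClC=C(Cl)Cl | starting material
9 | cesium 4-(but-3-en-1-yl)-2-methoxy-3-(methoxymethoxy)phenolate | C=CCCc1ccc([O-])c(OC)c1OCOC.[Cs+] | intermediate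
10 | 1-(but-3-en-1-yl)-4-{[(E)-1,2-dichloroethenyl]oxy}-3-methoxy-2-(methoxymethoxy)benzene | C=CCCc1ccc(O/C(Cl)=C\Cl)c(OC)c1OCOC | intermediate
11 | 1-(but-3-en-1-yl)-4-[(chloroethynyl)oxy]-3-methoxy-2-(methoxymethoxy)benzene | C=CCCc1ccc(OC#CCl)c(OC)c1OCOC | intermediate
12 | lithium [4-(but-3-en-1-yl)-2-methoxy-3-(methoxymethoxy)phenoxy]ethynide | C=CCCc1ccc(OC#C[Li])c(OC)c1OCOC | intermediate
13 | 1-(but-3-en-1-yl)-3-methoxy-2-(methoxymethoxy)-4-{[(triisopropylsilyl)ethynyl]oxy}benzene | C=CCCc1ccc(OC#C[Si](C(C)C)(C(C)C)C(C)C)c(OC)c1OCOC | intermediate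
14 | pent-4-ynoic acid | C#CCCC(=O)O | starting material
15 | S-phenyl pent-4-ynethioate | C#CCCC(=O)Sc1ccccc1 | intermediate
16 | tert-butyl 2-methoxyacetate | COCC(=O)OC(C)(C)C | starting material
17 | ethyl formate | CCOC=O | starting material
18 | sodium (1E)-3-tert-butoxy-2-methoxy-3-oxoprop-1-en-1-olate (enolate oxygen cis to the ester) | CC(C)(C)OC(=O)/C(OC)=C\[O-].[Na+] | intermediate
19 | tert-butyl (2E)-2-methoxy-3-{[(trifluoromethyl)sulfonyl]oxy}prop-2-enoate (triflate cis to the ester) | CC(C)(C)OC(=O)/C(OC)=C\OS(=O)(=O)C(F)(F)F | intermediate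
20 | tert-butyl (2E)-2-methoxy-8-oxo-8-(phenylsulfanyl)oct-2-en-4-ynoate (alkyne cis to the ester) | CC(C)(C)OC(=O)/C(OC)=C\C#CCCC(=O)Sc1ccccc1 | intermediate
21 | (2E)-2-methoxy-8-oxo-8-(phenylsulfanyl)oct-2-en-4-ynoic acid | OC(=O)/C(OC)=C\C#CCCC(=O)Sc1ccccc1 | intermediate
22 | S-phenyl 3-(3-methoxy-2-oxo-2H-pyran-6-yl)propanethioate | COc1ccc(CCC(=O)Sc2ccccc2)oc1=O | intermediate
23 | 9-{4-[3-methoxy-2-(methoxymethoxy)-4-{[(triisopropylsilyl)ethynyl]oxy}phenyl]butyl}-9-borabicyclo[3.3.1]nonane | CC(C)[Si](C#COc1ccc(CCCCB2C3CCCC2CCC3)c(OCOC)c1OC)(C(C)C)C(C)C | intermediate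
24 | 3-methoxy-6-{7-[3-methoxy-2-(methoxymethoxy)-4-{[(triisopropylsilyl)ethynyl]oxy}phenyl]-3-oxoheptyl}-2H-pyran-2-one | COc1ccc(CCC(=O)CCCCc2ccc(OC#C[Si](C(C)C)(C(C)C)C(C)C)c(OC)c2OCOC)oc1=O | intermediate
25 | 6-{7-[4-(ethynyloxy)-3-methoxy-2-(methoxymethoxy)phenyl]-3-oxoheptyl}-3-methoxy-2H-pyran-2-one (precursor of the key step) | COc1ccc(CCC(=O)CCCCc2ccc(OC#C)c(OC)c2OCOC)oc1=O | intermediate
26 | bridged lactone (racemic 2-oxabicyclo[2.2.2]octa-5,7-dien-3-one; bridgeheads are pyrone C3 with OMe and C6 with the chain, the former alkyne carries the aryloxy group, and chain and ring B span the bicycle) | COC12C=CC3(OC1=O)C=C2Oc1ccc(c(OCOC)c1OC)CCCCC(=O)CC3 | intermediate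
27 | juglanin A methoxymethyl ether (ring B phenol as MOM ether) | COc1ccc2cc1Oc1ccc(c(OCOC)c1OC)CCCCC(=O)CC2 | intermediate
28 | juglanin A | COc1ccc2cc1Oc1ccc(c(O)c1OC)CCCCC(=O)CC2 | target

Total step count: 15. Longest linear sequence: 10 steps (steps 1–6, then 12–15).

Steps most likely to fail

Step 14. The cycloaddition may be slower than thermal hydration or oligomerisation of the aryl ethynyl ether, because the 3-methoxy group lowers the acceptor strength of the pyrone and closing a 15-membered ring costs entropy. The fallback uses known chemistry, a diaryl ether formed by Ullmann macrocyclisation; it sets out from 7 and comes back to the route at 27. Hydroboration of 7 with 9-BBN gives the B-alkyl-9-BBN adduct F1, and iodinolysis (I2, NaOMe) gives the primary iodide F2. Zinc insertion (Zn dust, LiCl, THF) gives the alkylzinc iodide F3, which undergoes Fukuyama coupling (PdCl2(PPh3)2, THF/toluene, 25 °C) with S-phenyl 3-(3-bromo-4-methoxyphenyl)propanethioate F4, made from the commercial acid with thiophenol and DCC, to give the bromo ketone F5. TBAF frees the bromo phenol F6, and CuO/K2CO3 in refluxing pyridine at high dilution closes the diaryl ether to 27.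

Step 12. Transfer of the alkyl group from boron to the acyl–palladium intermediate may be slow, so that protodeboronation, thioester cleavage or base attack on the pyrone takes over. The fallback replaces the acyl coupling by olefin cross-metathesis and conjugate reduction; it sets out from 22 and 13 and comes back at 24. Liebeskind–Srogl coupling of 22 with tributyl(vinyl)stannane (Pd2(dba)3, tri(2-furyl)phosphine, Cu(O2PPh2)) gives the vinyl ketone F7. Cross-metathesis of F7 with 13 (second-generation Hoveyda–Grubbs catalyst, CH2Cl2, 40 °C) gives the E-enone F8. 1,4-Reduction with [(Ph3P)CuH]6 in toluene then gives 24.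

Step 11. Lactonisation may take the five-membered exo course, or stall if the alkene has isomerised during coupling so that the carboxyl cannot reach the alkyne. The fallback builds the ring by conjugate addition and cyclocondensation, which does not depend on alkene geometry; it sets out from 14 and 19 and comes back at 22. Sonogashira coupling of the free acid 14 with 19 gives the enynoic acid F9. Pyrrolidine adds at the alkyne terminus (1,6-addition) to give the aminodienoate F10. Hot aqueous AcOH/HCl hydrolyses the enamine, and the resulting 5-oxo-2-enoate lactonises with loss of tert-butanol to the pyrone acid F11. DCC/thiophenol then gives 22.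

Further compounds
F1 | step 14 | 9-{4-[3-methoxy-2-(methoxymethoxy)-4-[(triisopropylsilyl)oxy]phenyl]butyl}-9-borabicyclo[3.3.1]nonane | CC(C)[Si](Oc1ccc(CCCCB2C3CCCC2CCC3)c(OCOC)c1OC)(C(C)C)C(C)C
F2 | step 14 | [4-(4-iodobutyl)-2-methoxy-3-(methoxymethoxy)phenoxy]triisopropylsilane | ICCCCc1ccc(O[Si](C(C)C)(C(C)C)C(C)C)c(OC)c1OCOC
F3 | step 14 | {4-[3-methoxy-2-(methoxymethoxy)-4-[(triisopropylsilyl)oxy]phenyl]butyl}zinc iodide | I[Zn]CCCCc1ccc(O[Si](C(C)C)(C(C)C)C(C)C)c(OC)c1OCOC
F4 | step 14 | S-phenyl 3-(3-bromo-4-methoxyphenyl)propanethioate | COc1ccc(CCC(=O)Sc2ccccc2)cc1Br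
F5 | step 14 | 1-(3-bromo-4-methoxyphenyl)-7-{3-methoxy-2-(methoxymethoxy)-4-[(triisopropylsilyl)oxy]phenyl}heptan-3-one | COc1ccc(CCC(=O)CCCCc2ccc(O[Si](C(C)C)(C(C)C)C(C)C)c(OC)c2OCOC)cc1Br
F6 | step 14 | 1-(3-bromo-4-methoxyphenyl)-7-[4-hydroxy-3-methoxy-2-(methoxymethoxy)phenyl]heptan-3-one | COc1ccc(CCC(=O)CCCCc2ccc(O)c(OC)c2OCOC)cc1Br
F7 | step 12 | 3-methoxy-6-(3-oxopent-4-en-1-yl)-2H-pyran-2-one | COc1ccc(CCC(=O)C=C)oc1=O
F8 | step 12 | 3-methoxy-6-[(4E)-7-{3-methoxy-2-(methoxymethoxy)-4-{[(triisopropylsilyl)ethynyl]oxy}phenyl}-3-oxohept-4-en-1-yl]-2H-pyran-2-one | COc1ccc(CCC(=O)/C=C/CCc2ccc(OC#C[Si](C(C)C)(C(C)C)C(C)C)c(OC)c2OCOC)oc1=O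
F9 | step 11 | (6E)-8-tert-butoxy-7-methoxy-8-oxooct-6-en-4-ynoic acid | CC(C)(C)OC(=O)/C(OC)=C\C#CCCC(=O)O
F10 | step 11 | 8-tert-butoxy-7-methoxy-8-oxo-4-(pyrrolidin-1-yl)octa-4,6-dienoic acid (mixture of alkene isomers) | CC(C)(C)OC(=O)C(OC)=CC=C(CCC(=O)O)N1CCCC1
F11 | step 11 | 3-(3-methoxy-2-oxo-2H-pyran-6-yl)propanoic acid | COc1ccc(CCC(=O)O)oc1=O
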